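## The problem

The carbons are numbered as in a germacranolide: C1 is the furanone ketone, C2=C3 its enol ether, C4=C5 the trisubstituted alkene bearing the C15 hydroxymethyl group, C6 the lactone carbinol, C8 the ester carbinol, C10 the quaternary ether carbon with the C14 methyl group, and C11=C13 the exocyclic methylene next to the C12 lactone carbonyl. The target is a ten-membered carbocycle (C1 to C10) spanned by an oxygen bridge from C3 to C10, which makes C10–C1–C2–C3–O a 3(2H)-furanone. It is trans-fused along C6–C7 to an α-methylene-γ-butyrolactone and carries an (R)-2-methylbutanoate on C8.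

There are five stereocentres. C6, C7 and C8 are contiguous, so C6 can direct C7 (trans across the lactone) and, through a cyclic transition state, C8. The quaternary C10 is insulated from this triad by the C9 methylene and can neither control it nor be controlled by it, so it has to come from an enantiopure building block. The side-chain centre comes with its acid and must not see enolising base.

The α-methylene lactone (Michael acceptor, prone to slip its alkene into the ring), the furanone (a vinylogous ester, electrophilic at C3), the allylic alcohol and the ester exclude strong base, hydride and hard nucleophiles late in the route. Any aldehyde β to the furanone oxygen can also lose that oxygen by elimination. The crux is closing a ten-membered ring that holds a Z alkene and two further sp2 carbons, preferably with nothing left to do afterwards.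

The structure offers one handle for this: C3–C4 is the only single bond between two sp2 carbons of the carbocycle. C3 is the β-carbon of the furanone enone and can carry a methylthio group, which a methyl ketone and carbon disulfide provide. C4 carries a hydroxymethyl group that can direct an anti hydrostannation of a C4≡C5 alkyne, placing tin on C4 with the Z geometry that holds C3 and C6 on the same side.

## Retrosynthesis

**C3–C4 (28 to 27).** The target 28 is cut at C3–C4 to give stannane 27, which already has every stereocentre and functional group of 28. The neighbouring cuts are less attractive. Forming C4=C5 would mean making a trisubstituted Z alkene inside a medium ring. Closing through the furanone (O–C3 or C2–C3) would need a strained cyclic ynone or diketone first. The C3–C4 cut creates no stereocentre, and the forward step ends the synthesis. That step has to favour ring closure over oligomerisation, keep the alkene geometry, and tolerate the free alcohol, the lactone and the ester.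

**C4–Sn and the C15 hydroxyl (27 to 26 to 25).** Stannane 27 comes from alkynol 26 by hydroxyl-directed anti addition of tin hydride across C4≡C5, and 26 from silyl ether 25. Tin is introduced this late because it would not survive the bromine, zinc and azodicarboxylate of the earlier steps, and because a syn hydrometallation would give the wrong geometry. The alkyne itself is inert through all of those steps. The forward reaction must put tin on C4 (not C5), add anti, and leave the methylene lactone alone.

**C8–O (25 to 23 and 24).** Ester 25 is cut at the C8–O bond into alcohol 23 and (R)-2-methylbutanoic acid 24, with inversion at C8. The fragment union below is expected to give the 8S alcohol, one centre short of the target. An SN2 esterification introduces the side chain and corrects C8 in the same step, so no extra step is spent on the correction.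

**C7–C8 (23 to 12 and 22).** Alcohol 23 is cut at C7–C8 into aldehyde 12 and allylic bromide 22. This cut splits the molecule into two halves of similar size whose stereocentres have independent origins (C10 in 12, C6 in 22). It lets C6 set C7 and C8 in one Barbier addition, and it creates the exocyclic methylene by allylic transposition, so the lactone never needs an enolate methylenation. Cutting C6–C7 or C8–C9 would instead place the new stereocentres next to centres with no reliable control element. The forward step must go through the γ-carbon C7, anti to the C6 substituent, under conditions mild enough for the elimination-prone aldehyde 12.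

**The furanone half (12 back to 1).** Aldehyde 12 comes from alcohol 11 and silyl ether 10. The furanone of 10 is cut at C2–C3 and O–C3, which leads to hydroxy methyl ketone 7 and carbon disulfide 8. This one construction gives both the ring and the methylthio group the key step needs. Ketone 7 goes back through Weinreb amide 6, diol amide 5 and hydroxy lactone 4 to acetonide acid 2 and (S)-citramalic acid 1. The acid 1 supplies C1, C8, C9, C10 and C14 with the tertiary carbinol in the right configuration, which is simpler than making a tertiary alcohol by asymmetric catalysis.

**The lactone half (22 back to 13).** Bromide 22 comes from α-methylene lactone 20 by bromine addition and loss of HBr. Lactone 20 comes from ynone 18 by asymmetric transfer hydrogenation (which sets C6) and lactonisation. Ynone 18 comes from racemic alcohol 17, the zinc Barbier adduct of ynal 15 and methyl 2-(bromomethyl)acrylate 16. Ynal 15 comes from propargyl alcohol 13 through silyl ether 14. Propargyl alcohol thus supplies C4, C5 and C15; the acrylate supplies C7, C11, C12 and C13.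

## Roads not taken

**Alternative 1:** The cut is C1–C2. An open-chain aldehyde with a C2 iodoalkyne, A2, would be closed with CrCl2 and catalytic NiCl2 (Nozaki–Hiyama–Kishi addition) to the ten-membered propargylic alcohol A1. Oxidation to the ynone, removal of the silyl group on O10, oxa-Michael closure of the furanone and removal of the C15 silyl group would follow.
- Merits: this class of ring closure has a strong record for medium rings. The C1 configuration is irrelevant because it is oxidised away. The furanone is not carried through the synthesis.
- Weak points: A1 holds a C2≡C3 alkyne conjugated to the Z alkene inside a ten-membered ring that is also trans-fused to the lactone, so the closure works against considerable angle strain. The aldehyde of A2 sits on a fully substituted, silyloxy-bearing carbon. Three or four steps with oxidant, fluoride and base remain after ring closure while the methylene lactone and the ester are present. The enyne of A2 still needs a stereodefined C4 metal or halide, so the hydrometallation is not saved.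
- Comparison: Alternative 1 is better in the precedent for its ring-closing reaction. The chosen plan sets against this a product without a strained alkyne, a C10 oxygen that never needs protection, and no steps after ring closure.

**Alternative 2:** The cut is the O–C10 bond. Camphorsulfonic acid would open the 1,10-epoxide of the 3-keto germacranolide A4 at tertiary C10 by transannular attack of the ketone oxygen, and loss of a C2 proton would give the bridged enol ether A3. Oxidation at C1 and desilylation would complete the target.
- Merits: the step follows the probable biosynthesis. It forms the bridge within an existing ring, so it does not have to overcome the entropy of a medium-ring closure. C10 is set by inversion of a trans epoxide.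
- Weak points: the hard part, the ten-membered ring of A4 with an E 1(10)-alkene precursor, a Z 4,5-enone and the lactone, is not addressed by the key step. In A4 the epoxide is β to the ketone, so eliminative opening toward C2 competes under acid and base. Germacranolide epoxides also tend to cyclise through the C4=C5 alkene. The C10 configuration depends on the face selectivity of epoxidising a flexible macrocycle.
- Comparison: once A4 exists, the bridging step of Alternative 2 is probably easier than any ring-closing cross-coupling. The chosen plan sets against this that it needs no separately built macrocycle and takes C10 from citramalic acid without a selectivity question.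

**Alternative 3:** The cut is C7–C8. The bromomethyl butenolide aldehyde A6, with C3–C4 already in place, would be treated with CrCl2 (divalent chromium) so that the allylchromium adds through C7 to the C8 aldehyde and gives the tricyclic alcohol A5. Acylation and desilylation would follow.
- Merits: chromium-mediated allylation is a proven ring-closing reaction for medium and large rings. The C3–C4 bond would be made between two unstrained partners. The step forms the ring, two stereocentres and the exocyclic methylene together.
- Weak points: the allylic bromide of A6 cannot coexist with the zerovalent palladium or the tin hydride needed to make C3–C4, and the bromine-based route to the bromide is not compatible with the dienyl furanone. It would have to be unveiled from a protected allylic alcohol after the coupling, which costs several steps and an extra protecting-group level. The C8 outcome is also uncertain: in the open system the ring-locked allyl unit is expected to give the 8S epimer through a chair transition state, and whether the ring constraint in A6 reverses this cannot be predicted.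
- Comparison: Alternative 3 is better in the precedent for the ring-closing step. The chosen plan uses the same Barbier reaction, but between two fragments, where C6 controls the outcome predictably and the bromide never meets palladium. It pays for this with a thioether–stannane coupling that is established between two molecules but not for closing a ten-membered ring.

Key step: step 19

Assumption (remark on the chemistry): the zinc Barbier addition of step 15 is taken to follow the closed chair transition state and so to give the 8S alcohol 23. If it gives the 8R epimer F4 instead, step 16 becomes an acylation with retention (see the fallback to step 16).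

## Route

Step 1
Reactants: 1 (S)-citramalic acid
Product: 2 2-[(4S)-2,2,4-trimethyl-5-oxo-1,3-dioxolan-4-yl]acetic acid
Conditions: 2,2-dimethoxypropane, TsOH·H2O (cat.), rt
Reagents that add atoms: 2,2-dimethoxypropane, COC(C)(C)OC
Why: Acetonide formation of an α-hydroxy acid as its 1,3-dioxolan-4-one is the standard way to tell the two carboxyl groups of a 2-hydroxy diacid apart; the five-membered acetal forms in preference and leaves the CH2CO2H arm free, and the quaternary centre (future C10) is not touched.

Step 2
Reactants: 2 2-[(4S)-2,2,4-trimethyl-5-oxo-1,3-dioxolan-4-yl]acetic acid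
Product: 4 (3S)-3-hydroxy-3-methyloxolan-2-one, via hydroxyethyl dioxolanone 3 (not isolated)
Conditions: BH3·SMe2, THF, 0 °C to rt; MeOH quench; then TsOH·H2O (cat.), CH2Cl2, rt
Reagents that add atoms: none
Why: Borane reduces a free carboxylic acid much faster than the ester-like dioxolanone carbonyl; under acid the new primary alcohol then transacylates onto the dioxolanone (lactonisation with loss of acetone), giving a stable, known type of α-hydroxy lactone.

Step 3
Reactants: 4 (3S)-3-hydroxy-3-methyloxolan-2-one
Product: 5 (2S)-2,4-dihydroxy-N-methoxy-N,2-dimethylbutanamide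
Conditions: MeNH(OMe)·HCl, Me3Al, CH2Cl2, 0 °C to rt
Reagents that add atoms: N,O-dimethylhydroxylamine hydrochloride, CNOC.Cl
Why: Weinreb aminolysis of a lactone with the aluminium amide opens the ring to the hydroxy amide; the crude diol should be silylated at once so that it cannot relactonise.

Step 4
Reactants: 5 (2S)-2,4-dihydroxy-N-methoxy-N,2-dimethylbutanamide
Product: 6 (2S)-4-[(tert-butyldimethylsilyl)oxy]-2-hydroxy-N-methoxy-N,2-dimethylbutanamide
Conditions: TBSCl, imidazole, CH2Cl2, 0 °C
Reagents that add atoms: tert-butyldimethylsilyl chloride, CC(C)(C)[Si](C)(C)Cl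
Why: Silylation distinguishes the primary from the tertiary hydroxyl on steric grounds; the tertiary alcohol stays free for the later ring closure.

Step 5
Reactants: 6 (2S)-4-[(tert-butyldimethylsilyl)oxy]-2-hydroxy-N-methoxy-N,2-dimethylbutanamide
Product: 7 (3S)-5-[(tert-butyldimethylsilyl)oxy]-3-hydroxy-3-methylpentan-2-one
Conditions: MeMgBr (3 equiv), THF, −20 to 0 °C
Reagents that add atoms: methylmagnesium bromide, C[Mg]Br
Why: Weinreb ketone synthesis; the first equivalent deprotonates the tertiary alcohol and the chelated tetrahedral intermediate prevents over-addition, giving the methyl ketone whose methyl group becomes C2.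

Step 6
Reactants: 7 (3S)-5-[(tert-butyldimethylsilyl)oxy]-3-hydroxy-3-methylpentan-2-one; 8 carbon disulfide
Product: 10 (2S)-2-{2-[(tert-butyldimethylsilyl)oxy]ethyl}-2-methyl-5-(methylsulfanyl)furan-3(2H)-one, via ketene dithioacetal 9 (not isolated)
Conditions: NaH (3 equiv), CS2, THF/DMF, 0 °C; MeI (2 equiv), 0 °C to rt
Reagents that add atoms: iodomethane, CI
Why: The methyl ketone enolate adds to carbon disulfide and double S-methylation gives the α-oxo ketene dithioacetal (a standard construction); the tertiary alkoxide then closes onto it by addition–elimination with loss of methanethiolate to give the 5-methylthio-3(2H)-furanone, a known route to this heterocycle from α-hydroxy methyl ketones. A path through the xanthate of the tertiary alkoxide would converge on the same product.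

Step 7
Reactants: 10 (2S)-2-{2-[(tert-butyldimethylsilyl)oxy]ethyl}-2-methyl-5-(methylsulfanyl)furan-3(2H)-one
Product: 11 (2S)-2-(2-hydroxyethyl)-2-methyl-5-(methylsulfanyl)furan-3(2H)-one
Conditions: HF·pyridine, THF/pyridine, 0 °C to rt
Reagents that add atoms: none
Why: Buffered fluoride removes the primary silyl ether without offering a nucleophile that could displace the methylthio group from the vinylogous thioester.

Step 8
Reactants: 11 (2S)-2-(2-hydroxyethyl)-2-methyl-5-(methylsulfanyl)furan-3(2H)-one
Product: 12 2-[(2S)-2-methyl-5-(methylsulfanyl)-3-oxo-2,3-dihydrofuran-2-yl]acetaldehyde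
Conditions: Dess–Martin periodinane, CH2Cl2, 0 °C to rt; used at once
Reagents that add atoms: none
Why: Dess–Martin oxidation is base-free and leaves the sulfide alone; this matters because the aldehyde carries the furanone oxygen in the β-position and would eliminate under amine base.

Step 9
Reactants: 13 propargyl alcohol
Product: 14 tert-butyldimethyl(prop-2-yn-1-yloxy)silane
Conditions: TBSCl, imidazole, CH2Cl2, 0 °C to rt
Reagents that add atoms: tert-butyldimethylsilyl chloride, CC(C)(C)[Si](C)(C)Cl
Why: Routine silylation; the C15 oxygen has to be masked for the organolithium, zinc and Mitsunobu steps.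

Step 10
Reactants: 14 tert-butyldimethyl(prop-2-yn-1-yloxy)silane
Product: 15 4-[(tert-butyldimethylsilyl)oxy]but-2-ynal
Conditions: n-BuLi, THF, −78 °C; DMF; inverse quench into aq. KH2PO4
Reagents that add atoms: N,N-dimethylformamide, CN(C)C=O
Why: Formylation of a lithium acetylide with DMF and buffered inverse quench is the standard preparation of ynals; the new carbon is C6.

Step 11
Reactants: 15 4-[(tert-butyldimethylsilyl)oxy]but-2-ynal; 16 methyl 2-(bromomethyl)acrylate
Product: 17 methyl (±)-7-[(tert-butyldimethylsilyl)oxy]-4-hydroxy-2-methylidenehept-5-ynoate
Conditions: Zn dust, THF/sat. aq. NH4Cl, 0 °C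
Reagents that add atoms: none
Why: Zinc Barbier allylation of an aldehyde with a 2-(bromomethyl)acrylate is a standard entry to the γ-hydroxy-α-methylene ester; it forms C6–C7 and is kept cold and short so that the hydroxy ester, not the lactone, is isolated.

Step 12
Reactants: 17 methyl (±)-7-[(tert-butyldimethylsilyl)oxy]-4-hydroxy-2-methylidenehept-5-ynoate
Product: 18 methyl 7-[(tert-butyldimethylsilyl)oxy]-2-methylidene-4-oxohept-5-ynoate
Conditions: Dess–Martin periodinane, CH2Cl2, 0 °C
Reagents that add atoms: none
Why: Dess–Martin oxidation of a propargylic alcohol to the ynone erases the racemic centre under non-basic conditions, so the CH2 group between ketone and acrylate should not move the alkene into conjugation.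

Step 13
Reactants: 18 methyl 7-[(tert-butyldimethylsilyl)oxy]-2-methylidene-4-oxohept-5-ynoate
Product: 20 (5S)-5-{3-[(tert-butyldimethylsilyl)oxy]prop-1-yn-1-yl}-3-methylideneoxolan-2-one, via hydroxy ester 19 (not isolated)
Conditions: Ru(p-cymene)[(S,S)-TsDPEN] (1 mol%), i-PrOH, rt; then TsOH·H2O (cat.), CH2Cl2, rt
Reagents that add atoms: none
Why: Noyori asymmetric transfer hydrogenation of an alkynyl ketone sets C6: the bifunctional ruthenium hydride differentiates the alkynyl from the alkyl side, and by analogy with simple alkynyl alkyl ketones the (S,S)-ligand should give the 4S carbinol (to be confirmed; the (R,R)-catalyst is the remedy if the sense is opposite). Acid then closes the γ-hydroxy ester to the lactone with loss of methanol.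

Step 14
Reactants: 20 (5S)-5-{3-[(tert-butyldimethylsilyl)oxy]prop-1-yn-1-yl}-3-methylideneoxolan-2-one
Product: 22 (5S)-3-(bromomethyl)-5-{3-[(tert-butyldimethylsilyl)oxy]prop-1-yn-1-yl}furan-2(5H)-one, via dibromide 21 (not isolated)
Conditions: Br2, CH2Cl2, −40 °C; then Et3N (1.05 equiv), −40 to 0 °C
Reagents that add atoms: bromine, BrBr
Why: Bromine should add to the 1,1-disubstituted alkene faster than to the alkyne, which two propargylic oxygens deactivate; amine-induced loss of HBr from the tertiary α-bromide and a ring C–H then gives the endocyclic butenolide with the allylic bromide, the same addition–elimination that turns methacrylates into 2-(bromomethyl)acrylates. Base is limited to one equivalent at low temperature because the C6–H of the product is acidic.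

Step 15
Reactants: 12 2-[(2S)-2-methyl-5-(methylsulfanyl)-3-oxo-2,3-dihydrofuran-2-yl]acetaldehyde; 22 (5S)-3-(bromomethyl)-5-{3-[(tert-butyldimethylsilyl)oxy]prop-1-yn-1-yl}furan-2(5H)-one
Product: 23 (2S)-2-{(2S)-2-hydroxy-2-[(2S,3R)-2-{3-[(tert-butyldimethylsilyl)oxy]prop-1-yn-1-yl}-4-methylidene-5-oxooxolan-3-yl]ethyl}-2-methyl-5-(methylsulfanyl)furan-3(2H)-one (6S,7R,8S,10S in germacranolide numbering)
Conditions: Zn dust, THF/sat. aq. NH4Cl, 0 °C to rt
Reagents that add atoms: none
Why: Barbier allylation with a 3-(bromomethyl)butenolide: the allylzinc reacts through its γ-carbon C7 in a closed six-membered chair, forming C7–C8 and moving the alkene to C11=C13. The aldehyde should approach anti to the C6 alkynyl group, which sets C7 trans to C6; with the ring-locked allyl geometry and the aldehyde substituent equatorial, the chair places O8 syn to C11, i.e. 8S, the epimer of what the target needs. The neutral aqueous medium spares the elimination-prone aldehyde.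

Step 16
Reactants: 23 the 8S alcohol of step 15; 24 (R)-2-methylbutanoic acid
Product: 25 (1R)-1-[(2S,3R)-2-{3-[(tert-butyldimethylsilyl)oxy]prop-1-yn-1-yl}-4-methylidene-5-oxooxolan-3-yl]-2-[(2S)-2-methyl-5-(methylsulfanyl)-3-oxo-2,3-dihydrofuran-2-yl]ethyl (2R)-2-methylbutanoate
Conditions: PPh3, diisopropyl azodicarboxylate, toluene, 0 °C to rt
Reagents that add atoms: none
Why: Mitsunobu esterification: the carboxylate displaces the oxyphosphonium group at C8 with inversion, so the side chain is introduced and C8 corrected to 8R together. The conditions are neutral and do not enolise the acid's own stereocentre.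

Step 17
Reactants: 25 the silyl ether ester of step 16
Product: 26 (1R)-1-[(2S,3R)-2-(3-hydroxyprop-1-yn-1-yl)-4-methylidene-5-oxooxolan-3-yl]-2-[(2S)-2-methyl-5-(methylsulfanyl)-3-oxo-2,3-dihydrofuran-2-yl]ethyl (2R)-2-methylbutanoate
Conditions: HF·pyridine, THF/pyridine, 0 °C
Reagents that add atoms: none
Why: Buffered fluoride cleaves the primary propargylic silyl ether and frees the hydroxyl that has to direct the next step; neither the ester nor the methylene lactone is expected to react.

Step 18
Reactants: 26 the alkynol of step 17
Product: 27 (1R)-1-[(2S,3R)-2-[(1Z)-3-hydroxy-2-(tributylstannyl)prop-1-en-1-yl]-4-methylidene-5-oxooxolan-3-yl]-2-[(2S)-2-methyl-5-(methylsulfanyl)-3-oxo-2,3-dihydrofuran-2-yl]ethyl (2R)-2-methylbutanoate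
Conditions: Bu3SnH, [Cp*RuCl]4 (2.5 mol%), CH2Cl2, rt, dark
Reagents that add atoms: tributyltin hydride, CCCC[SnH](CCCC)CCCC
Why: Ruthenium-catalysed trans-hydrostannation of a propargylic alcohol: the free C15 hydroxyl hydrogen-bonds to the chloride ligand and steers tin to the proximal carbon C4, while hydrogen is delivered anti to C5. This gives the Z stannane with C6 and tin cis, the geometry the ring closure needs.

Step 19
Reactants: 27 the Z alkenylstannane of step 18
Product: 28 the target, 15-hydroxy-1-oxo-3,10-epoxygermacra-2,4(Z),11(13)-trien-6,12-olide 8-[(2R)-2-methylbutanoate] (6R,7R,8R,10S)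
Conditions: Pd(PPh3)4 (20 mol%), copper thiophene-2-carboxylate (3 equiv), THF, 50 °C, syringe-pump addition to a final 1 mM
Reagents that add atoms: none
Why: The copper carboxylate (monovalent copper) binds the sulfur and polarises the C3–S bond, zerovalent palladium inserts, the alkenyl group moves from tin to palladium with retention (the carboxylate takes up tin, copper takes up methanethiolate), and reductive elimination forms C3–C4; no base is involved. The closest known reaction is the intermolecular Liebeskind–Srogl-type coupling of heteroaryl and vinylogous thioesters with organostannanes, with macrocyclising Stille couplings as the model for running such a step in ring-closing mode. The ten-membered carbocycle closes by sp2–sp2 reductive elimination from an eleven-membered palladacycle, with both new ring alkenes (C2=C3 and C4=C5) endocyclic and the oxygen bridge already in place. No stereocentre is formed; the CIP descriptor of C6 changes from S to R only because the priority of C5 changes when tin is replaced by carbon. The step needs retention of the Z geometry, which stereoretentive tin-to-palladium transfer provides, and ring closure ahead of oligomerisation, which high dilution and the substrate's shape favour: the Z alkene, the trans lactone and the quaternary C10 turn C3 and C4 toward each other. It also needs tolerance of the free allylic alcohol, the methylene lactone and the ester, which the neutral conditions should give.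

## Compound list

1 | (S)-citramalic acid | OC(=O)[C@](C)(CC(=O)O)O | starting material
2 | 2-[(4S)-2,2,4-trimethyl-5-oxo-1,3-dioxolan-4-yl]acetic acid | CC1(C)OC(=O)[C@](C)(CC(=O)O)O1 | intermediate
3 | (5S)-5-(2-hydroxyethyl)-2,2,5-trimethyl-1,3-dioxolan-4-one | CC1(C)OC(=O)[C@](C)(CCO)O1 | intermediate
4 | (3S)-3-hydroxy-3-methyloxolan-2-one | C[C@]1(O)CCOC1=O | intermediate
5 | (2S)-2,4-dihydroxy-N-methoxy-N,2-dimethylbutanamide | CON(C)C(=O)[C@@](C)(O)CCO | intermediate
6 | (2S)-4-[(tert-butyldimethylsilyl)oxy]-2-hydroxy-N-methoxy-N,2-dimethylbutanamide | CON(C)C(=O)[C@@](C)(O)CCO[Si](C)(C)C(C)(C)C | intermediate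
7 | (3S)-5-[(tert-butyldimethylsilyl)oxy]-3-hydroxy-3-methylpentan-2-one | CC(=O)[C@@](C)(O)CCO[Si](C)(C)C(C)(C)C | intermediate
8 | carbon disulfide | S=C=S | starting material
9 | (4S)-6-[(tert-butyldimethylsilyl)oxy]-4-hydroxy-4-methyl-1,1-bis(methylsulfanyl)hex-1-en-3-one | CSC(SC)=CC(=O)[C@@](C)(O)CCO[Si](C)(C)C(C)(C)C | intermediate
10 | (2S)-2-{2-[(tert-butyldimethylsilyl)oxy]ethyl}-2-methyl-5-(methylsulfanyl)furan-3(2H)-one | CSC1=CC(=O)[C@](C)(CCO[Si](C)(C)C(C)(C)C)O1 | intermediate
11 | (2S)-2-(2-hydroxyethyl)-2-methyl-5-(methylsulfanyl)furan-3(2H)-one | CSC1=CC(=O)[C@](C)(CCO)O1 | intermediate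
12 | 2-[(2S)-2-methyl-5-(methylsulfanyl)-3-oxo-2,3-dihydrofuran-2-yl]acetaldehyde | CSC1=CC(=O)[C@](C)(CC=O)O1 | intermediate
13 | propargyl alcohol | C#CCO | starting material
14 | tert-butyldimethyl(prop-2-yn-1-yloxy)silane | C#CCO[Si](C)(C)C(C)(C)C | intermediate
15 | 4-[(tert-butyldimethylsilyl)oxy]but-2-ynal | O=CC#CCO[Si](C)(C)C(C)(C)C | intermediate
16 | methyl 2-(bromomethyl)acrylate | C=C(CBr)C(=O)OC | starting material
17 | methyl (±)-7-[(tert-butyldimethylsilyl)oxy]-4-hydroxy-2-methylidenehept-5-ynoate | C=C(CC(O)C#CCO[Si](C)(C)C(C)(C)C)C(=O)OC | intermediate
18 | methyl 7-[(tert-butyldimethylsilyl)oxy]-2-methylidene-4-oxohept-5-ynoate | C=C(CC(=O)C#CCO[Si](C)(C)C(C)(C)C)C(=O)OC | intermediate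
19 | methyl (4S)-7-[(tert-butyldimethylsilyl)oxy]-4-hydroxy-2-methylidenehept-5-ynoate | C=C(C[C@H](O)C#CCO[Si](C)(C)C(C)(C)C)C(=O)OC | intermediate
20 | (5S)-5-{3-[(tert-butyldimethylsilyl)oxy]prop-1-yn-1-yl}-3-methylideneoxolan-2-one | O=C1O[C@H](C#CCO[Si](C)(C)C(C)(C)C)CC1=C | intermediate
21 | (5S)-3-bromo-3-(bromomethyl)-5-{3-[(tert-butyldimethylsilyl)oxy]prop-1-yn-1-yl}oxolan-2-one (both C3 epimers) | O=C1O[C@H](C#CCO[Si](C)(C)C(C)(C)C)CC1(Br)CBr | intermediate
22 | (5S)-3-(bromomethyl)-5-{3-[(tert-butyldimethylsilyl)oxy]prop-1-yn-1-yl}furan-2(5H)-one | O=C1O[C@H](C#CCO[Si](C)(C)C(C)(C)C)C=C1CBr | intermediate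
23 | (2S)-2-{(2S)-2-hydroxy-2-[(2S,3R)-2-{3-[(tert-butyldimethylsilyl)oxy]prop-1-yn-1-yl}-4-methylidene-5-oxooxolan-3-yl]ethyl}-2-methyl-5-(methylsulfanyl)furan-3(2H)-one | C=C1C(=O)O[C@H](C#CCO[Si](C)(C)C(C)(C)C)[C@H]1[C@@H](O)C[C@]2(C)OC(SC)=CC2=O | intermediate
24 | (R)-2-methylbutanoic acid | OC(=O)[C@H](C)CC | starting material
25 | (1R)-1-[(2S,3R)-2-{3-[(tert-butyldimethylsilyl)oxy]prop-1-yn-1-yl}-4-methylidene-5-oxooxolan-3-yl]-2-[(2S)-2-methyl-5-(methylsulfanyl)-3-oxo-2,3-dihydrofuran-2-yl]ethyl (2R)-2-methylbutanoate | C=C1C(=O)O[C@H](C#CCO[Si](C)(C)C(C)(C)C)[C@H]1[C@H](OC(=O)[C@H](C)CC)C[C@]2(C)OC(SC)=CC2=O | intermediate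
26 | (1R)-1-[(2S,3R)-2-(3-hydroxyprop-1-yn-1-yl)-4-methylidene-5-oxooxolan-3-yl]-2-[(2S)-2-methyl-5-(methylsulfanyl)-3-oxo-2,3-dihydrofuran-2-yl]ethyl (2R)-2-methylbutanoate | C=C1C(=O)O[C@H](C#CCO)[C@H]1[C@H](OC(=O)[C@H](C)CC)C[C@]2(C)OC(SC)=CC2=O | intermediate
27 | (1R)-1-[(2S,3R)-2-[(1Z)-3-hydroxy-2-(tributylstannyl)prop-1-en-1-yl]-4-methylidene-5-oxooxolan-3-yl]-2-[(2S)-2-methyl-5-(methylsulfanyl)-3-oxo-2,3-dihydrofuran-2-yl]ethyl (2R)-2-methylbutanoate | C=C1C(=O)O[C@H](/C=C(/CO)[Sn](CCCC)(CCCC)CCCC)[C@H]1[C@H](OC(=O)[C@H](C)CC)C[C@]2(C)OC(SC)=CC2=O | intermediate
28 | target CNP0307052.2: 15-hydroxy-1-oxo-3,10-epoxygermacra-2,4(Z),11(13)-trien-6,12-olide 8-[(2R)-2-methylbutanoate] (6R,7R,8R,10S) | C=C1C(=O)O[C@@H]2/C=C(/CO)C3=CC(=O)[C@](C)(C[C@@H](OC(=O)[C@H](C)CC)[C@@H]12)O3 | target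

## Step count and risks

Total: 19 steps. Longest linear sequence: 13 steps (steps 1 to 8, then 15 to 19, from 1). The lactone branch (steps 9 to 14) joins at step 15.

**Step 19 (key step).**
- What may go wrong: bimolecular coupling and oligomerisation may outrun ring closure. The allylic-alcohol stannane may lose tin by protonation while transmetalation is slow. The eleven-membered palladacycle may be reluctant to undergo reductive elimination because of transannular strain. The reaction is established between two molecules but has not been used to close a medium ring.
- Fallback: change the transferring element and reach the nucleophile by another sequence. Starting from 27, iododestannylation (I2, CH2Cl2, 0 °C, retention) would give the Z alkenyl iodide F1. Miyaura borylation (PdCl2(dppf), bis(pinacolato)diboron, KOAc) would give the alkenyl pinacol boronate F2, which is inert to the thioether in the absence of copper. F2 would then be closed under the thioether–boronate protocol (Pd2(dba)3, tri(2-furyl)phosphine, copper thiophene-2-carboxylate) on which this coupling type was first established. The route is rejoined at 28.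
- If neither nucleophile closes the ring, the closure has to move to C7–C8 (A6 to A5), at the cost set out under Alternative 3.

**Step 16.**
- What may go wrong: elimination across C7–C8 from the oxyphosphonium intermediate; attack of the weakly acidic carboxylic acid at phosphorus instead of carbon (acylation with retention); participation of the lactone carbonyl, leading to lactone migration. The carbinol is secondary and flanked by a branched carbon.
- Fallback: separate inversion from acylation. Starting from 23, a Mitsunobu reaction with the more acidic chloroacetic acid would give the inverted chloroacetate F3. Thiourea would remove the chloroacetyl group under near-neutral conditions to give the 8R alcohol F4. Steglich esterification with 24 (carbodiimide, catalytic 4-dimethylaminopyridine) then proceeds with retention and rejoins the route at 25. The same last step applies if step 15 gives F4 directly.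

**Step 18.**
- What may go wrong: the sulfur of the furanone may deactivate the ruthenium catalyst; tin hydride may reduce the methylene lactone by conjugate addition; tin may be delivered to C5.
- Fallback: change the hydrometallating agent. Starting from 26, hydroxyl-directed trans-hydrosilylation with BnMe2SiH and the same catalyst (a silane is a much weaker reductant) would give the C4 benzyldimethylsilyl alkene F5. Iododesilylation (N-iodosuccinimide, hexafluoroisopropanol, retention) would give the iodide F1. Palladium-catalysed stannylation with hexabutylditin (Pd(PPh3)4) rejoins the route at 27.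

**Step 15.**
- What may go wrong: loss of the furanone oxygen from aldehyde 12 by β-elimination before it is trapped; coupling through C13 instead of C7; incomplete face selectivity at C7; migration of the lactone to O8 in the product.
- Fallback: replace the Barbier reagent with an isolable allylboron reagent. Starting from 22, palladium-catalysed borylation (Pd2(dba)3, bis(pinacolato)diboron) would give the allyl pinacol boronate F6. Its Sc(OTf)3-catalysed allylboration of 12 runs through the same closed chair without zinc or water and rejoins the route at 23.

**Step 14.**
- What may go wrong: racemisation at C6 through the furanolate once the butenolide has formed and amine is still present; addition of bromine to the alkyne; loss of HBr toward the exocyclic bromomethylene isomer.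
- Fallback: carry out the bromination–elimination on the open-chain ester, where C6–H is not part of a butenolide, and lactonise last. Starting from 19 (isolated before the acid treatment of step 13), silylation (Et3SiCl, imidazole) would give the triethylsilyl ether F7. Bromine and then triethylamine would give the open-chain Z allylic bromide F8. Zinc Barbier addition of F8 to 12 is expected, with this Z-type allyl geometry in the chair, to give the 7,8-relationship of the target directly, as hydroxy ester F9. The open question then becomes the face selectivity with respect to C6. Steglich acylation with 24 would give F10, and HF·pyridine followed by a trace of acid would remove both silyl groups and close the lactone. The route is rejoined at 26, and steps 15 to 17 are by-passed.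

## Further compounds

F1 | step 19 | C4 iodide corresponding to 27: (1R)-1-[(2S,3R)-2-[(1Z)-3-hydroxy-2-iodoprop-1-en-1-yl]-4-methylidene-5-oxooxolan-3-yl]-2-[(2S)-2-methyl-5-(methylsulfanyl)-3-oxo-2,3-dihydrofuran-2-yl]ethyl (2R)-2-methylbutanoate | C=C1C(=O)O[C@H](/C=C(/CO)I)[C@H]1[C@H](OC(=O)[C@H](C)CC)C[C@]2(C)OC(SC)=CC2=O
F2 | step 19 | C4 pinacol boronate corresponding to 27 (boron cis to C6, same configuration at all centres) | C=C1C(=O)O[C@H](/C=C(/CO)B3OC(C)(C)C(C)(C)O3)[C@H]1[C@H](OC(=O)[C@H](C)CC)C[C@]2(C)OC(SC)=CC2=O
F3 | step 16 | 8R chloroacetate: C8-inverted chloroacetic ester of 23 | C=C1C(=O)O[C@H](C#CCO[Si](C)(C)C(C)(C)C)[C@H]1[C@H](OC(=O)CCl)C[C@]2(C)OC(SC)=CC2=O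
F4 | step 16 | 8R alcohol: C8 epimer of 23 | C=C1C(=O)O[C@H](C#CCO[Si](C)(C)C(C)(C)C)[C@H]1[C@H](O)C[C@]2(C)OC(SC)=CC2=O
F5 | step 18 | C4 benzyldimethylsilyl alkene corresponding to 27 (silicon cis to C6) | C=C1C(=O)O[C@H](/C=C(/CO)[Si](C)(C)Cc3ccccc3)[C@H]1[C@H](OC(=O)[C@H](C)CC)C[C@]2(C)OC(SC)=CC2=O
F6 | step 15 | (5S)-5-{3-[(tert-butyldimethylsilyl)oxy]prop-1-yn-1-yl}-3-[(4,4,5,5-tetramethyl-1,3,2-dioxaborolan-2-yl)methyl]furan-2(5H)-one | O=C1O[C@H](C#CCO[Si](C)(C)C(C)(C)C)C=C1CB2OC(C)(C)C(C)(C)O2
F7 | step 14 | methyl (4S)-7-[(tert-butyldimethylsilyl)oxy]-2-methylidene-4-[(triethylsilyl)oxy]hept-5-ynoate | C=C(C[C@H](O[Si](CC)(CC)CC)C#CCO[Si](C)(C)C(C)(C)C)C(=O)OC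
F8 | step 14 | methyl (2Z,4S)-2-(bromomethyl)-7-[(tert-butyldimethylsilyl)oxy]-4-[(triethylsilyl)oxy]hept-2-en-5-ynoate | COC(=O)/C(CBr)=C/[C@H](O[Si](CC)(CC)CC)C#CCO[Si](C)(C)C(C)(C)C
F9 | step 14 | open-chain hydroxy ester with the target configuration at C6, C7, C8 and C10 (6-O-triethylsilyl, 15-O-tert-butyldimethylsilyl, methyl ester at C12) | CC[Si](CC)(CC)O[C@H](C#CCO[Si](C)(C)C(C)(C)C)[C@H](C(=C)C(=O)OC)[C@H](O)C[C@]1(C)OC(SC)=CC1=O
F10 | step 14 | 8-O-[(2R)-2-methylbutanoate] of F9 | CC[Si](CC)(CC)O[C@H](C#CCO[Si](C)(C)C(C)(C)C)[C@H](C(=C)C(=O)OC)[C@H](OC(=O)[C@H](C)CC)C[C@]1(C)OC(SC)=CC1=O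
A1 | alternative 1 | ten-membered propargylic alcohol (C1 carbinol, C2≡C3 alkyne, 10-O-triethylsilyl, 15-O-tert-butyldimethylsilyl) | C=C1C(=O)O[C@@H]2/C=C(/CO[Si](C)(C)C(C)(C)C)C#C[C@@H](O)[C@](C)(C[C@@H](OC(=O)[C@H](C)CC)[C@@H]12)O[Si](CC)(CC)CC
A2 | alternative 1 | open-chain C1 aldehyde with C2 iodoalkyne (precursor of A1) | C=C1C(=O)O[C@H](/C=C(/CO[Si](C)(C)C(C)(C)C)C#CI)[C@H]1[C@H](OC(=O)[C@H](C)CC)C[C@@](C)(C=O)O[Si](CC)(CC)CC
A3 | alternative 2 | 1-hydroxy bridged enol ether (15-O-tert-butyldimethylsilyl) | C=C1C(=O)O[C@@H]2/C=C(/CO[Si](C)(C)C(C)(C)C)C3=C[C@@H](O)[C@](C)(C[C@@H](OC(=O)[C@H](C)CC)[C@@H]12)O3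
A4 | alternative 2 | 1,10-epoxy-3-oxogermacra-4(Z),11(13)-dien-6,12-olide 8-[(2R)-2-methylbutanoate], 15-O-tert-butyldimethylsilyl (precursor of A3) | C=C1C(=O)O[C@@H]2/C=C(/CO[Si](C)(C)C(C)(C)C)C(=O)C[C@H]3O[C@]3(C)C[C@@H](OC(=O)[C@H](C)CC)[C@@H]12
A5 | alternative 3 | 8-hydroxy 15-O-tert-butyldimethylsilyl tricycle | C=C1C(=O)O[C@@H]2/C=C(/CO[Si](C)(C)C(C)(C)C)C3=CC(=O)[C@](C)(C[C@@H](O)[C@@H]12)O3
A6 | alternative 3 | open-chain C8 aldehyde with 3-(bromomethyl)butenolide, C3–C4 bond in place (precursor of A5) | BrCC1=C[C@@H](/C=C(/CO[Si](C)(C)C(C)(C)C)C2=CC(=O)[C@](C)(CC=O)O2)OC1=O
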